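Numbering used for the target: lactone ring A is O1, C2 (C=O), C3 (H), C4, C5; C6 is the exocyclic carbon; ring B is the aryl ring on C4 and ring C the aryl ring on C6.

## The problem

Rubrolide A is a (Z)-γ-benzylidene butenolide: ring A carries one 3,5-dibromo-4-hydroxyphenyl ring on C4 (ring B) and a second, identical one on C6 (ring C). There is no stereocentre; the only stereo-element is the C5=C6 double bond, which must be Z (ring C on the side of O1). What resists a short synthesis is the fully substituted C4–C5–C6 region: the aryl–C4 bond, the C5–O1 enol-ester bond and the C5=C6 bond all meet there, and the usual plans make them one at a time from two different aryl building blocks although rings B and C are the same. The Z geometry is the thermodynamic one (in the E isomer ring C would be pressed against ring B), so it can be set by equilibration if the closing conditions allow it. The enol lactone is an acylating agent: hydroxide or alkoxide opens it and the freed enolate can reclose on carbon to a cyclopentene-1,3-dione, so the end of the route has to be acidic or neutral. The four C–Br bonds exclude late steps with low-valent metals or organolithiums, and a phenol ring not yet brominated is a carbon nucleophile at its ortho positions, so the timing of bromination matters. The feature exploited here is that C4, C5 and C6 with rings B and C form a hidden C2v-symmetric 1,3-diarylpropan-2-one (C5 its carbonyl carbon, C4 and C6 its two equivalent benzylic carbons), while C2 and C3 with the lactone oxygens are glyoxylic acid.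

## Retrosynthesis

**10 to 9.** Only the π bond C5=C6 is cut, by formal addition of water, which gives the 5-hydroxybutenolide 9, the ring-chain tautomer of keto-enoic acid 8. The neighbouring cut, the whole C5=C6 bond (butenolide plus aryl aldehyde), would make ring C a building block of its own and leave the C4–aryl bond unsolved. The single stereocentre of 9 is erased again, so the geometry is left to an elimination with one regiochemical option (C6–H; C4 has no hydrogen) that can be run reversibly under acid to give Z.

**9 (and 8, 7) to 5 + 6.** The bonds cut are C3=C4 (aldol condensation, through aldol adduct 7) and O1–C5 (addition of the carboxyl OH to the ketone). A cut at C4–aryl or C4–C5 would keep a preformed heterocycle and two different aryl reagents. The C3=C4 cut uncovers ketone 5, whose two α-carbons are identical, so the question of which benzylic carbon becomes C4 and which C6 does not arise. The precursor is a symmetric acyclic ketone plus the two-carbon commodity acid 6. The forward reaction must form C3–C4, O1–C5 and C5=C6 in one operation, stop after one condensation, and leave the rings alone. The four bromines secure the last point, since every position ortho to OH is occupied and the para positions carry the side chains.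

**5 to 4.** Four C–Br bonds are cut. Bromination at this stage, and not on the finished butenolide or on acid 1 (where a second bromination ortho to OMe is slow), lets the bromines act as blocking groups in the key step and lets the key step deliver the natural product itself. The forward reaction must brominate the rings faster than the α-carbons of the ketone.

**4 to 3.** Two O–CH3 bonds are cut. The methyl ethers serve only the ketone-forming step, where free phenols would be acylated.

**3 to 1 + 1.** The C(O)–CH2 bond of the ketone (C4–C5 of the target) is cut with return of CO2: a decarboxylative Claisen-type dimerisation of arylacetic acid 1 through β-keto acid 2. The whole carbon skeleton of 10 is therefore two molecules of 1 and one of 6.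

## Roads not taken

**Alternative 1:** The most obvious plan cuts C5=C6 completely (condensation) and the C4–aryl bond (cross-coupling).
- Forward: Suzuki coupling of a 4-halo- or 4-sulfonyloxybutenolide with a 4-methoxyphenylboronic acid under Pd(PPh3)4 would give 4-(4-methoxyphenyl)furan-2(5H)-one A1. The key step would be a vinylogous aldol condensation of A1 with the 4-methoxy-substituted aromatic aldehyde (2-silyloxyfuran, then base-induced elimination) to rubrolide E di-O-methyl ether A2, followed by demethylation and fourfold bromination.
- Why the chosen plan is better: this route brings rings B and C in as two reagents in two separate C–C bond formations. It needs a preformed heterocycle, zerovalent palladium and an amine-base elimination on the base-sensitive enol lactone. Bromination must come last, on a compound with the electron-rich C5=C6 enol-ester bond. It needs five to six steps against four and makes no use of the identity of the two rings.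

**Alternative 2:** Cut O1–C5 (lactonisation onto an alkyne) and C4–C5 (sp2–sp coupling).
- Forward: coupling of (Z)-3-iodo-3-(4-methoxyphenyl)prop-2-enoic acid A3 with a terminal 4-alkoxyphenylalkyne (Pd(PPh3)4, CuI, amine) would give enynoic acid A4. A4 closes by 5-exo-dig anti-addition of the carboxylate to the metal-bound alkyne to give A2 with Z geometry.
- Why the chosen plan is better: the competing 6-endo-dig mode leads to the isomeric 4,6-bis(4-methoxyphenyl)-2H-pyran-2-one A5, and the outcome depends on metal and aryl electronics. A3 needs its own geometry-controlled synthesis, two metals are used, the aryl units are again two different reagents, and demethylation and bromination still follow.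

**Alternative 3:** Cut O1–C5 and C4–C5 as above, but take both halves from one terminal arylalkyne plus carbon dioxide, another reading of the identical rings B and C.
- Forward: carboxylation and esterification of the alkyne would give ethyl 3-(4-methoxyphenyl)prop-2-ynoate A6. Pd(OAc)2/phosphine-catalysed addition of the C–H bond of a second alkyne molecule across A6 would give enynoate A7.
- Why the chosen plan is better: the addition is syn, so in A7 the ester stands trans to the alkyne (E geometry) and cannot lactonise onto it. An E-to-Z isomerisation, ester hydrolysis, the 5-exo/6-endo question of alternative 2 (A5), deprotection and bromination would all follow. That is seven or more steps with two catalytic metals against four metal-free steps.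

Key step: step 4

Remark on the chemistry: glyoxylic acid is taken as its commercial monohydrate (2,2-dihydroxyacetic acid, compound 6), and the geometry planned for is that of the target SMILES (Z, ring C syn to O1).

## Route

Step 1
Reactants: 1 (4-methoxyphenyl)acetic acid (two molecules)
Product: 3 1,3-bis(4-methoxyphenyl)propan-2-one, via β-keto acid 2 (not isolated)
Conditions: DCC (1.0 equiv), DMAP (0.25 equiv), CH2Cl2, 0 °C → rt
Reagents that add atoms: none
Why: Carbodiimide/DMAP-mediated decarboxylative Claisen-type self-condensation of an arylacetic acid: the activated acid C-acylates the benzylic carbon of a second arylacetyl unit to give 2, which loses CO2 spontaneously to the symmetric ketone.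

Step 2
Reactants: 3 1,3-bis(4-methoxyphenyl)propan-2-one
Product: 4 1,3-bis(4-hydroxyphenyl)propan-2-one
Conditions: BBr3 (4 equiv), CH2Cl2, −78 °C → rt; then H2O
Reagents that add atoms: none
Why: Lewis-acid cleavage of aryl methyl ethers (BBr3 demethylation); the ketone only coordinates boron and is released on hydrolysis.

Step 3
Reactants: 4 1,3-bis(4-hydroxyphenyl)propan-2-one
Product: 5 1,3-bis(3,5-dibromo-4-hydroxyphenyl)propan-2-one
Conditions: Br2 (4.1 equiv), NaOAc (4.5 equiv), AcOH, 15 °C → rt, dark
Reagents that add atoms: bromine, BrBr
Why: Electrophilic aromatic bromination of phenols: para is blocked by the CH2 group, so both bromines of each ring enter ortho to OH; ring bromination is far faster than ketone enolisation, and the acetate buffer removes the HBr that would catalyse α-bromination.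

Step 4
Reactants: 5 1,3-bis(3,5-dibromo-4-hydroxyphenyl)propan-2-one; 6 glyoxylic acid monohydrate
Product: 10 rubrolide A [(Z)-5-(3,5-dibromo-4-hydroxybenzylidene)-4-(3,5-dibromo-4-hydroxyphenyl)furan-2(5H)-one], via aldol acid 7 (not isolated), via keto-enoic acid 8 (not isolated), via hydroxybutenolide 9 (not isolated)
Conditions: 6 (1.5 equiv), TsOH·H2O (1.0 equiv), 1,4-dioxane, 100 °C; then PhMe, reflux with azeotropic removal of water
Reagents that add atoms: none
Why: Acid-catalysed crossed aldol condensation of an enolisable ketone with glyoxylic acid, pseudo-acid ring closure and dehydration of the resulting 5-hydroxybutenolide are reaction types with close precedent on benzyl ketones and are run here in one flask. The enol of 5 adds to the protonated aldehyde of 6 to form the C3–C4 bond (7), and loss of water gives the 4-oxo-2-enoic acid 8, whose E and Z isomers interconvert under acid. In the Z isomer of 8 the carboxyl OH adds to the C5 ketone (5-exo-trig closure of ring A) to give lactol 9. Under water removal 9 loses water across C5–C6, either by ionisation of the protonated lactol OH and loss of a C6 proton or through the C5–C6 enol of open-chain 8 and enol lactonisation; C6 holds the only β-hydrogens, so no regioisomer can form. No stereocentre remains; the C5=C6 geometry is set under reversible protonation and should settle as Z, with ring C syn to O1 and away from ring B, because the E isomer would force rings B and C into each other. Site selectivity between the two α-carbons is not needed because 5 is C2v-symmetric, and a second condensation is held back by closure to 9, which takes the ketone out of play. The phenol rings should stay untouched because every position ortho or para to OH carries Br or carbon, which shuts the ortho-hydroxyalkylation that glyoxylic acid undergoes with an unblocked p-alkylphenol.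

## Compound list

1 | (4-methoxyphenyl)acetic acid | COc1ccc(CC(=O)O)cc1 | starting material
2 | 2,4-bis(4-methoxyphenyl)-3-oxobutanoic acid (racemic) | COc1ccc(CC(=O)C(C(=O)O)c2ccc(OC)cc2)cc1 | intermediate (not isolated)
3 | 1,3-bis(4-methoxyphenyl)propan-2-one | COc1ccc(CC(=O)Cc2ccc(OC)cc2)cc1 | intermediate
4 | 1,3-bis(4-hydroxyphenyl)propan-2-one | Oc1ccc(CC(=O)Cc2ccc(O)cc2)cc1 | intermediate
5 | 1,3-bis(3,5-dibromo-4-hydroxyphenyl)propan-2-one | O=C(Cc1cc(Br)c(O)c(Br)c1)Cc1cc(Br)c(O)c(Br)c1 | intermediate
6 | glyoxylic acid monohydrate (2,2-dihydroxyacetic acid) | OC(O)C(=O)O | starting material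
7 | 3,5-bis(3,5-dibromo-4-hydroxyphenyl)-2-hydroxy-4-oxopentanoic acid (diastereomer mixture, racemic) | OC(=O)C(O)C(c1cc(Br)c(O)c(Br)c1)C(=O)Cc1cc(Br)c(O)c(Br)c1 | intermediate (not isolated)
8 | (Z)-3,5-bis(3,5-dibromo-4-hydroxyphenyl)-4-oxopent-2-enoic acid | OC(=O)/C=C(/c1cc(Br)c(O)c(Br)c1)C(=O)Cc1cc(Br)c(O)c(Br)c1 | intermediate (not isolated)
9 | 5-(3,5-dibromo-4-hydroxybenzyl)-4-(3,5-dibromo-4-hydroxyphenyl)-5-hydroxyfuran-2(5H)-one (racemic) | O=C1C=C(c2cc(Br)c(O)c(Br)c2)C(O)(Cc2cc(Br)c(O)c(Br)c2)O1 | intermediate (not isolated)
10 | rubrolide A, (Z)-5-(3,5-dibromo-4-hydroxybenzylidene)-4-(3,5-dibromo-4-hydroxyphenyl)furan-2(5H)-one | O=C1C=C(c2cc(Br)c(O)c(Br)c2)/C(=C/c2cc(Br)c(O)c(Br)c2)O1 | target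

## Step count and risks

Total step count: 4. Longest linear sequence: 4 (1 → 3 → 4 → 5 → 10; compound 6 is purchased).

**Step 4 (key step).** The intermolecular acid-catalysed aldol addition of the electron-poor, sparingly soluble ketone may be slow, so that glyoxylic acid is consumed by self-reaction. The sequence may also stall at the lactol stage through incomplete dehydration. The fallback separates C–C bond formation from ring closure and masks the phenols; it sets out from 5 and returns at 10.
- O-Methylation of both phenols (MeI, K2CO3, acetone) should give 1,3-bis(3,5-dibromo-4-methoxyphenyl)propan-2-one F1.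
- Its lithium enolate (LiN(SiMe3)2, THF, −78 °C) should add to ethyl glyoxylate to give ethyl 3,5-bis(3,5-dibromo-4-methoxyphenyl)-2-hydroxy-4-oxopentanoate F2.
- Acidic ester hydrolysis with β-elimination and ring closure (aqueous HCl, AcOH, 100 °C; acid is chosen to avoid a retro-aldol) should give 5-(3,5-dibromo-4-methoxybenzyl)-4-(3,5-dibromo-4-methoxyphenyl)-5-hydroxyfuran-2(5H)-one F3.
- Dehydration with Ac2O/NaOAc at 100 °C, usable here because no free phenol is present, should give rubrolide A di-O-methyl ether F4.
- BBr3 in CH2Cl2 then cleaves both hindered methyl ethers under acidic conditions, which the enol lactone tolerates, to give 10.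

**Step 3.** Competing α-bromination of the enolisable benzylic ketone, or over-bromination of the rings to bromodienones, may erode the ring-selective tetrabromination. The fallback moves bromination behind the annulation, where no ketone is left; it sets out from 3 and returns at 10.
- Condensation of 3 with 6 under the conditions of step 4 should give rubrolide E di-O-methyl ether F5 (the same compound as A2). The anisole rings are far less prone to hydroxyalkylation than free phenols.
- BBr3 in CH2Cl2 should give rubrolide E F6.
- Br2 (4 equiv) with KBr in dioxane–water at room temperature should brominate both phenol rings ortho to OH and give 10.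

**Step 1.** O-to-N acyl migration in the activated acid (N-acylurea formation) and further activation of β-keto acid 2 before it decarboxylates (acylketene-derived self-condensation) may divert material. The fallback uses a classical ester Claisen condensation; it sets out from 1 and returns at 3.
- Fischer esterification (MeOH, H2SO4) should give methyl (4-methoxyphenyl)acetate F7.
- Self-condensation with NaH in THF should give methyl 2,4-bis(4-methoxyphenyl)-3-oxobutanoate F8.
- Hydrolysis and decarboxylation in aqueous HCl/AcOH at reflux should give 3.

## Further compounds

F1 | step 4 | 1,3-bis(3,5-dibromo-4-methoxyphenyl)propan-2-one | COc1c(Br)cc(CC(=O)Cc2cc(Br)c(OC)c(Br)c2)cc1Br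
F2 | step 4 | ethyl 3,5-bis(3,5-dibromo-4-methoxyphenyl)-2-hydroxy-4-oxopentanoate (diastereomer mixture, racemic) | CCOC(=O)C(O)C(c1cc(Br)c(OC)c(Br)c1)C(=O)Cc1cc(Br)c(OC)c(Br)c1
F3 | step 4 | 5-(3,5-dibromo-4-methoxybenzyl)-4-(3,5-dibromo-4-methoxyphenyl)-5-hydroxyfuran-2(5H)-one (racemic) | O=C1C=C(c2cc(Br)c(OC)c(Br)c2)C(O)(Cc2cc(Br)c(OC)c(Br)c2)O1
F4 | step 4 | rubrolide A di-O-methyl ether, (Z)-5-(3,5-dibromo-4-methoxybenzylidene)-4-(3,5-dibromo-4-methoxyphenyl)furan-2(5H)-one | O=C1C=C(c2cc(Br)c(OC)c(Br)c2)/C(=C/c2cc(Br)c(OC)c(Br)c2)O1
F5 | step 3 | rubrolide E di-O-methyl ether, (Z)-5-(4-methoxybenzylidene)-4-(4-methoxyphenyl)furan-2(5H)-one | O=C1C=C(c2ccc(OC)cc2)/C(=C/c2ccc(OC)cc2)O1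
F6 | step 3 | rubrolide E, (Z)-5-(4-hydroxybenzylidene)-4-(4-hydroxyphenyl)furan-2(5H)-one | O=C1C=C(c2ccc(O)cc2)/C(=C/c2ccc(O)cc2)O1
F7 | step 1 | methyl (4-methoxyphenyl)acetate | COC(=O)Cc1ccc(OC)cc1
F8 | step 1 | methyl 2,4-bis(4-methoxyphenyl)-3-oxobutanoate (racemic) | COC(=O)C(c1ccc(OC)cc1)C(=O)Cc1ccc(OC)cc1
A1 | alternative 1 | 4-(4-methoxyphenyl)furan-2(5H)-one | O=C1C=C(c2ccc(OC)cc2)CO1
A2 | alternative 1 | rubrolide E di-O-methyl ether, (Z)-5-(4-methoxybenzylidene)-4-(4-methoxyphenyl)furan-2(5H)-one | O=C1C=C(c2ccc(OC)cc2)/C(=C/c2ccc(OC)cc2)O1
A3 | alternative 2 | (Z)-3-iodo-3-(4-methoxyphenyl)prop-2-enoic acid | OC(=O)/C=C(\I)c1ccc(OC)cc1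
A4 | alternative 2 | (Z)-3,5-bis(4-methoxyphenyl)pent-2-en-4-ynoic acid | OC(=O)/C=C(\C#Cc1ccc(OC)cc1)c1ccc(OC)cc1
A5 | alternative 2 | 4,6-bis(4-methoxyphenyl)-2H-pyran-2-one | O=c1cc(-c2ccc(OC)cc2)cc(-c2ccc(OC)cc2)o1
A6 | alternative 3 | ethyl 3-(4-methoxyphenyl)prop-2-ynoate | CCOC(=O)C#Cc1ccc(OC)cc1
A7 | alternative 3 | ethyl (E)-3,5-bis(4-methoxyphenyl)pent-2-en-4-ynoate | CCOC(=O)/C=C(/C#Cc1ccc(OC)cc1)c1ccc(OC)cc1
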